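**Plan**

- Retrosynthesis: the bicyclo[3.2.1]oct-3-ene-2,8-dione is cut at C8–C5 and C1–C7 together, leading back to a 4-alkenylcyclobutenone. Further cuts are C3–C4 (vinyllithium plus semisquarate), C5–allyl with C4–I (carbomagnesiation–iodination of an alkyne) and C6–C7 (propargylation of veratraldehyde).
- Forward: the C4–C7 chain is assembled first and the four-membered ring is attached. One flask then closes the six-membered enedione ring (C8–C5) and the cyclopentanone ring (C1–C7).
- Enabling feature: ring C1–C2–C3–C4–C5–C8 is a cyclohexa-2,4-dienone in disguise. C8 is a former ketene carbon and C5 the end of the diene C2=C3–C4=C5, so C8–C5 is the σ-bond of a 6π closure. C1, the α-carbon of the resulting β-alkoxy enone, lies 1,5 to benzylic C7, whose electron-rich aryl group supports a cation.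
- Stereochemistry: C6 comes from (R)-but-3-yn-2-ol by chirality transfer. C5 is set by allylic-strain-controlled induction from C6 in the 6π closure. C7 (aryl exo, trans to methyl) and C1 are set in the cation capture; the first-formed C7 configuration is deliberately erased.

Key step: step 7

Assumption: the palladium/zinc propargylation is taken to proceed with net inversion at the propargylic carbon (anti SN2′ oxidative addition, then cyclic SE2′ addition), so the (R)-mesylate gives the (2S) centre; if the sense were opposite, the (S)-alcohol would be used.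

**Route**

Step 1
Reactants: 1 (R)-but-3-yn-2-ol
Product: 2 (R)-but-3-yn-2-yl methanesulfonate
Conditions: MsCl, Et3N, CH2Cl2, −78 → 0 °C
Reagents that add atoms: methanesulfonyl chloride CS(=O)(=O)Cl
Why: O-sulfonylation of a secondary alcohol does not touch the stereocentre, so the (R) configuration should be kept.

Step 2
Reactants: 2 (R)-but-3-yn-2-yl methanesulfonate; 3 3,4-dimethoxybenzaldehyde (veratraldehyde)
Product: 5 (1S,2S)-1-(3,4-dimethoxyphenyl)-2-methylbut-3-yn-1-ol, via allenylzinc reagent 4 (not isolated)
Conditions: Pd(OAc)2 (5 mol %), PPh3 (5 mol %), Et2Zn (3 equiv), THF, −78 → −20 °C; aq. NH4Cl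
Reagents that add atoms: none
Why: Marshall propargylation, in which zerovalent palladium opens the mesylate anti-SN2′, diethylzinc gives allenylzinc 4, and cyclic SE2′ addition to the aldehyde should set C2 (the later C6) as S by chirality transfer with the carbinol centre anti; the carbinol configuration is of no consequence because it is ionised in step 7.

Step 3
Reactants: 5 (1S,2S)-1-(3,4-dimethoxyphenyl)-2-methylbut-3-yn-1-ol
Product: 7 (1S,2S,3Z)-1-(3,4-dimethoxyphenyl)-3-(iodomethylidene)-2-methylhex-5-en-1-ol, via alkenylmagnesium chelate 6 (not isolated)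
Conditions: allylMgBr (4 equiv), Et2O, 0 °C → reflux; then I2, THF, −78 → 0 °C; aq. Na2S2O3
Reagents that add atoms: allylmagnesium bromide C=CC[Mg]Br; iodine II
Why: Hydroxyl-directed anti-carbomagnesiation of an alkynol by an allylic Grignard reagent should deliver allyl to the internal alkyne carbon and leave magnesium on the terminal carbon, held cis to the carbinol chain in a six-membered chelate, and iodinolysis with retention then gives the (Z)-iodide.

Step 4
Reactants: 7 (1S,2S,3Z)-1-(3,4-dimethoxyphenyl)-3-(iodomethylidene)-2-methylhex-5-en-1-ol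
Product: 8 4-[(1S,2S,3Z)-3-(iodomethylidene)-1-methoxy-2-methylhex-5-en-1-yl]-1,2-dimethoxybenzene
Conditions: NaH, MeI, THF, 0 °C → rt
Reagents that add atoms: iodomethane CI
Why: Williamson etherification of the alkoxide; the vinyl iodide has no β-hydrogen for elimination, and the methyl ether serves as protection in step 6 and as the benzylic leaving group in step 7.

Step 5
Reactants: 9 3,4-di(propan-2-yloxy)cyclobut-3-ene-1,2-dione (diisopropyl squarate)
Product: 11 3-(propan-2-yloxy)cyclobut-3-ene-1,2-dione, via hydroxycyclobutenone 10 (not isolated)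
Conditions: LiAlH(OtBu)3, THF, −78 °C, aq. HCl work-up; crude 10 then conc. HCl (cat.), CH2Cl2, 0 °C → rt
Reagents that add atoms: none
Why: Hindered-hydride 1,2-reduction of one squarate carbonyl followed by acid-catalysed allylic transposition with loss of propan-2-ol is the standard passage from a dialkyl squarate to a semisquarate.

Step 6
Reactants: 8 4-[(1S,2S,3Z)-3-(iodomethylidene)-1-methoxy-2-methylhex-5-en-1-yl]-1,2-dimethoxybenzene; 11 3-(propan-2-yloxy)cyclobut-3-ene-1,2-dione
Product: 14 4-[(1Z,3S,4S)-4-(3,4-dimethoxyphenyl)-4-methoxy-3-methyl-2-(prop-2-en-1-yl)but-1-en-1-yl]-4-methoxy-3-(propan-2-yloxy)cyclobut-2-en-1-one (both epimers at ring C4), via vinyllithium 12 (not isolated), via lithium alkoxide 13 (not isolated)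
Conditions: t-BuLi (2.1 equiv), Et2O, −78 °C; 11, THF, −78 °C; then MeOTf, −78 → 0 °C
Reagents that add atoms: methyl trifluoromethanesulfonate COS(=O)(=O)C(F)(F)F
Why: Iodine–lithium exchange with retention of alkene geometry, 1,2-addition to the carbonyl of 11 that is not part of the vinylogous ester, and O-methylation of the lithium alkoxide; the new ring stereocentre forms as both epimers, which is immaterial because it becomes sp2 in step 7.

Step 7
Reactants: 14 4-[(1Z,3S,4S)-4-(3,4-dimethoxyphenyl)-4-methoxy-3-methyl-2-(prop-2-en-1-yl)but-1-en-1-yl]-4-methoxy-3-(propan-2-yloxy)cyclobut-2-en-1-one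
Product: 17 (1S,5S,6R,7R)-7-(3,4-dimethoxyphenyl)-3-methoxy-6-methyl-5-(prop-2-en-1-yl)bicyclo[3.2.1]oct-3-ene-2,8-dione (Kadsurenin D), via dienylketene 15 (not isolated), via cyclohexadienone 16 (not isolated)
Conditions: MeCN (0.01 M), 70 °C; then −35 °C, TfOH (10 mol %), −35 → 0 °C; 1 M aq. HCl work-up
Reagents that add atoms: water O
Why: Proposed new method: heating opens the cyclobutenone conrotatorily (C8–C3 σ-bond; methoxy outward, alkenyl inward) to dienylketene 15, whose disrotatory 6π-electrocyclisation forms C8–C5 and the six-membered ring of dienone 16, and acid then ionises the benzylic methyl ether so that C1, the α-carbon of the β-isopropoxy enone, captures the C7 cation in a 5-(enolexo)-exo-trig closure of the cyclopentanone ring, the O-isopropyl oxocarbenium ion at C2 being hydrolysed on work-up. The closest known reaction types are the Moore rearrangement of 4-alkenylcyclobutenones (ring opening, then 6π closure of the dienylketene) and the acid-promoted quinone monoketal–propenylarene (5+2) annulation, which runs through the same 6-allylcyclohexadienone bearing a benzylic cation; the merger in one flask, with the electrocyclic cascade stopping at a non-aromatisable dienone, is what is new. C5 is set in the 6π step under control of C6: because the C6 chain is cis to C3 across C4=C5, allylic 1,3-strain keeps the C6–H in the diene plane and the ketene carbon should add to the face anti to the CH(OMe)Ar group, which is the (5S) sense. C1 is fixed by C5 since the one-carbon bridge can only close cis, and C7 is set in the cation capture, where the aryl group should take the exo position trans to the C6 methyl group whatever the configuration of the ether was. The step needs C-capture rather than O-capture of the cation and no [3,3] shift of the allyl group in 16; the low ring-opening temperature expected for a 4-alkoxy-4-alkenylcyclobutenone, the low temperature of the acid stage and the reversibility of O-capture under acid are relied on.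

**Compound list**

1 | (R)-but-3-yn-2-ol | C[C@@H](O)C#C | starting material
2 | (R)-but-3-yn-2-yl methanesulfonate | C[C@@H](OS(C)(=O)=O)C#C | intermediate
3 | 3,4-dimethoxybenzaldehyde | COc1ccc(C=O)cc1OC | starting material
4 | ethyl[(aS)-buta-1,2-dien-1-yl]zinc (allenylzinc reagent) | [H]C(C)=[C@]=C([H])[Zn]CC | intermediate
5 | (1S,2S)-1-(3,4-dimethoxyphenyl)-2-methylbut-3-yn-1-ol | COc1ccc([C@@H](O)[C@@H](C)C#C)cc1OC | intermediate
6 | (5S,6S)-6-(3,4-dimethoxyphenyl)-5-methyl-4-(prop-2-en-1-yl)-5,6-dihydro-1,2-oxamagnesine (alkenylmagnesium chelate; Mg bonded to O and to the vinyl carbon) | C=CCC1=C[Mg]O[C@H](c2ccc(OC)c(OC)c2)[C@H]1C | intermediate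
7 | (1S,2S,3Z)-1-(3,4-dimethoxyphenyl)-3-(iodomethylidene)-2-methylhex-5-en-1-ol | C=CC/C(=C/I)[C@H](C)[C@H](O)c1ccc(OC)c(OC)c1 | intermediate
8 | 4-[(1S,2S,3Z)-3-(iodomethylidene)-1-methoxy-2-methylhex-5-en-1-yl]-1,2-dimethoxybenzene | C=CC/C(=C/I)[C@H](C)[C@H](OC)c1ccc(OC)c(OC)c1 | intermediate
9 | 3,4-di(propan-2-yloxy)cyclobut-3-ene-1,2-dione | CC(C)OC1=C(OC(C)C)C(=O)C1=O | starting material
10 | 4-hydroxy-2,3-di(propan-2-yloxy)cyclobut-2-en-1-one (racemic) | CC(C)OC1=C(OC(C)C)C(=O)C1O | intermediate
11 | 3-(propan-2-yloxy)cyclobut-3-ene-1,2-dione | CC(C)OC1=CC(=O)C1=O | intermediate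
12 | [(1Z,3S,4S)-4-(3,4-dimethoxyphenyl)-4-methoxy-3-methyl-2-(prop-2-en-1-yl)but-1-en-1-yl]lithium | C=CC/C(=C/[Li])[C@H](C)[C@H](OC)c1ccc(OC)c(OC)c1 | intermediate
13 | lithium alkoxide of the 4-hydroxy analogue of 14 (both epimers at ring C4) | C=CC/C(=C/C1(O[Li])C(=O)C=C1OC(C)C)[C@H](C)[C@H](OC)c1ccc(OC)c(OC)c1 | intermediate
14 | 4-[(1Z,3S,4S)-4-(3,4-dimethoxyphenyl)-4-methoxy-3-methyl-2-(prop-2-en-1-yl)but-1-en-1-yl]-4-methoxy-3-(propan-2-yloxy)cyclobut-2-en-1-one (both epimers at ring C4) | C=CC/C(=C/C1(OC)C(=O)C=C1OC(C)C)[C@H](C)[C@H](OC)c1ccc(OC)c(OC)c1 | intermediate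
15 | (3Z,5Z,7S,8S)-8-(3,4-dimethoxyphenyl)-4,8-dimethoxy-7-methyl-3-(propan-2-yloxy)-6-(prop-2-en-1-yl)octa-1,3,5-trien-1-one (dienylketene) | O=C=C/C(OC(C)C)=C(OC)\C=C(\CC=C)[C@H](C)[C@H](OC)c1ccc(OC)c(OC)c1 | intermediate
16 | (6S)-6-[(1S,2S)-1-(3,4-dimethoxyphenyl)-1-methoxypropan-2-yl]-4-methoxy-3-(propan-2-yloxy)-6-(prop-2-en-1-yl)cyclohexa-2,4-dien-1-one | O=C1C=C(OC(C)C)C(OC)=C[C@]1(CC=C)[C@H](C)[C@H](OC)c1ccc(OC)c(OC)c1 | intermediate
17 | (1S,5S,6R,7R)-7-(3,4-dimethoxyphenyl)-3-methoxy-6-methyl-5-(prop-2-en-1-yl)bicyclo[3.2.1]oct-3-ene-2,8-dione (Kadsurenin D) | C=CC[C@]12C=C(OC)C(=O)[C@H](C1=O)[C@H](c1ccc(OC)c(OC)c1)[C@H]2C | target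

**Count and risks**

Total step count: 7. Longest linear sequence: 6 steps (steps 1, 2, 3, 4, 6, 7); step 5 is a one-step side branch.

Steps most likely to fail:

1. Step 7 (proposed new method). Three processes threaten it. Facial control in the 6π closure may be poor, giving the C5 epimer relative to C6. The allyl group of open dienone 16 may migrate by [3,3] shift (to the carbonyl oxygen or to C3) or 16 may dimerise at the ring-opening temperature. The benzylic cation may be captured by the carbonyl oxygen or lost by elimination instead of being captured by C1.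

2. Step 3. The Grignard reagent may metalate the terminal alkyne C–H before carbomagnesiation, leading to double iodination or recovered alkyne, or add with poor regiocontrol. The fallback builds the same alkene geometry by syn-carbometalation of a silylalkyne. It sets out from 5: O-methylation (NaH, MeI) gives 4-[(1S,2S)-1-methoxy-2-methylbut-3-yn-1-yl]-1,2-dimethoxybenzene F1, and C-silylation (n-BuLi, Me3SiCl) gives the silylalkyne [(3S,4S)-4-(3,4-dimethoxyphenyl)-4-methoxy-3-methylbut-1-yn-1-yl]trimethylsilane F2. syn-Allylzincation with allylzinc bromide (THF, reflux) should place zinc on the silicon-bearing carbon and allyl on the other; protonolysis then gives the vinylsilane [(1Z,3S,4S)-4-(3,4-dimethoxyphenyl)-4-methoxy-3-methyl-2-(prop-2-en-1-yl)but-1-en-1-yl]trimethylsilane F3, with silicon cis to the stereogenic chain. Iododesilylation with N-iodosuccinimide (MeCN, 0 °C), with retention, returns to the route at 8.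

3. Step 6. The vinyllithium may abstract the vinylic proton of 11 or add at the vinylogous-ester carbonyl, and O-methylation of the hindered alkoxide may be incomplete. The fallback replaces the basic organolithium by a non-basic organochromium reagent and separates the etherification. It sets out from 8 and 11: Nozaki–Hiyama–Kishi addition (CrCl2, NiCl2 cat., DMF/THF, rt) to the strained ketone carbonyl should give 4-[(1Z,3S,4S)-4-(3,4-dimethoxyphenyl)-4-methoxy-3-methyl-2-(prop-2-en-1-yl)but-1-en-1-yl]-4-hydroxy-3-(propan-2-yloxy)cyclobut-2-en-1-one F4. Methylation with MeI and Ag2O returns to the route at 14.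

Further compounds

F1 | step 3 | 4-[(1S,2S)-1-methoxy-2-methylbut-3-yn-1-yl]-1,2-dimethoxybenzene | COc1ccc([C@@H](OC)[C@@H](C)C#C)cc1OC
F2 | step 3 | [(3S,4S)-4-(3,4-dimethoxyphenyl)-4-methoxy-3-methylbut-1-yn-1-yl]trimethylsilane | COc1ccc([C@@H](OC)[C@@H](C)C#C[Si](C)(C)C)cc1OC
F3 | step 3 | [(1Z,3S,4S)-4-(3,4-dimethoxyphenyl)-4-methoxy-3-methyl-2-(prop-2-en-1-yl)but-1-en-1-yl]trimethylsilane | C=CC/C(=C/[Si](C)(C)C)[C@H](C)[C@H](OC)c1ccc(OC)c(OC)c1
F4 | step 6 | 4-[(1Z,3S,4S)-4-(3,4-dimethoxyphenyl)-4-methoxy-3-methyl-2-(prop-2-en-1-yl)but-1-en-1-yl]-4-hydroxy-3-(propan-2-yloxy)cyclobut-2-en-1-one (both epimers at ring C4) | C=CC/C(=C/C1(O)C(=O)C=C1OC(C)C)[C@H](C)[C@H](OC)c1ccc(OC)c(OC)c1
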